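**Retrosynthetic overview**
1. Target 28 ⇐ silyl ether 27 (C14–O deprotection only).
2. 27 ⇐ acyclic bromo-ester aldehyde 24 by one chromium-catalysed asymmetric intramolecular 2-(methoxycarbonyl)allylation: it forms C7–C8, both stereocentres and the ten-membered carbocycle (first ring); the γ-lactone (second ring) closes on work-up.
3. 24 ⇐ triene 21 + methyl 2-(bromomethyl)acrylate (cross-metathesis at C7=C11); the C15 ester comes from a Mitsunobu reaction.
4. 21 ⇐ aldehyde 12 + phosphonate 15 (Horner–Wadsworth–Emmons sets the ring-cis C1(10) alkene that carries C14).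
5. 12 ⇐ dienol 8 (Johnson–Claisen sets the ring-trans C4 alkene that carries C15) ⇐ bromoallyl ether 3, DMF, allylMgBr. The usual intermolecular Barbier lactone plus ring-closing metathesis is not used.

Assumption: germacrane numbering is used (C7/C8 ring fusion, C12 lactone carbonyl, C13 exocyclic CH2, C14 on C10, C15 on C4); L* = enantiopure 3,6-di-tert-butyl-1,8-bis(4-isopropyl-4,5-dihydro-1,3-oxazol-2-yl)-9H-carbazole, and the ligand antipode that gives (7R,8S) is settled by a trial run.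

**Step 1**
Reactants: 1 4-methoxybenzyl alcohol; 2 2,3-dibromoprop-1-ene
Product: 3 1-{[(2-bromoprop-2-en-1-yl)oxy]methyl}-4-methoxybenzene
Conditions: NaH, Bu4NI (cat.), THF, 0 °C to rt
Reagents that add atoms: none
Why: Williamson ether synthesis; the alkoxide displaces the allylic bromide by SN2 while the vinylic bromide is inert; no stereocentre.

**Step 2**
Reactants: 3 1-{[(2-bromoprop-2-en-1-yl)oxy]methyl}-4-methoxybenzene; 4 N,N-dimethylformamide
Product: 6 2-{[(4-methoxybenzyl)oxy]methyl}prop-2-enal, via vinyllithium 5 (not isolated)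
Conditions: t-BuLi (2.1 equiv), Et2O, −78 °C; then DMF, −78 to 0 °C; aq. NH4Cl
Reagents that add atoms: none
Why: bromine–lithium exchange followed by Bouveault formylation of the 2-lithioallyl ether; no stereocentre; the enal is used at once.

**Step 3**
Reactants: 6 2-{[(4-methoxybenzyl)oxy]methyl}prop-2-enal; 7 allylmagnesium bromide
Product: 8 2-{[(4-methoxybenzyl)oxy]methyl}hexa-1,5-dien-3-ol (racemic)
Conditions: allylMgBr, Et2O, −78 °C
Reagents that add atoms: none
Why: Grignard 1,2-addition to the enal; the carbinol centre is left racemic because step 4 erases it.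

**Step 4**
Reactants: 8 2-{[(4-methoxybenzyl)oxy]methyl}hexa-1,5-dien-3-ol; 9 triethyl orthoacetate
Product: 11 ethyl (4Z)-4-{[(4-methoxybenzyl)oxy]methyl}octa-4,7-dienoate, via ketene acetal 10 (not isolated)
Conditions: MeC(OEt)3, EtCO2H (cat.), 140 °C, EtOH distilled off
Reagents that add atoms: none
Why: Johnson–Claisen rearrangement; in the chair transition state the allyl-bearing carbinol substituent sits equatorial, so C6 ends trans to the new ester chain and cis to CH2OPMB, which is the geometry of the ring-trans C4=C5 alkene.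

**Step 5**
Reactants: 11 ethyl (4Z)-4-{[(4-methoxybenzyl)oxy]methyl}octa-4,7-dienoate
Product: 12 (4Z)-4-{[(4-methoxybenzyl)oxy]methyl}octa-4,7-dienal
Conditions: i-Bu2AlH (1.05 equiv), CH2Cl2, −78 °C
Reagents that add atoms: none
Why: ester half-reduction through the aluminium hemiacetal, which is stable at −78 °C; the alkene geometry is untouched.

**Step 6**
Reactants: 13 triethyl phosphonoacetate; 14 2-bromo-1,1-diethoxyethane
Product: 15 ethyl 2-(diethoxyphosphoryl)-4,4-diethoxybutanoate (racemic)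
Conditions: NaH, NaI (cat.), DMF, 90 °C
Reagents that add atoms: none
Why: SN2 C-alkylation of the phosphonoacetate anion with iodide assistance; the new centre is lost in step 7.

**Step 7**
Reactants: 12 (4Z)-4-{[(4-methoxybenzyl)oxy]methyl}octa-4,7-dienal; 15 ethyl 2-(diethoxyphosphoryl)-4,4-diethoxybutanoate
Product: 16 ethyl (2E,6Z)-2-(2,2-diethoxyethyl)-6-{[(4-methoxybenzyl)oxy]methyl}deca-2,6,9-trienoate
Conditions: NaH, THF, 0 °C to rt
Reagents that add atoms: none
Why: Horner–Wadsworth–Emmons olefination; the stabilised phosphonate gives mainly the (E)-enoate (ester trans to the chain), which puts the acetal arm cis to the chain as needed for the ring-cis C1(10) alkene; the minor (Z) isomer is removed by chromatography.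

**Step 8**
Reactants: 16 ethyl (2E,6Z)-2-(2,2-diethoxyethyl)-6-{[(4-methoxybenzyl)oxy]methyl}deca-2,6,9-trienoate
Product: 17 (2E,6Z)-2-(2,2-diethoxyethyl)-6-{[(4-methoxybenzyl)oxy]methyl}deca-2,6,9-trien-1-ol
Conditions: i-Bu2AlH (2.5 equiv), CH2Cl2, −78 to 0 °C
Reagents that add atoms: none
Why: 1,2-reduction of the conjugated ester to the allylic alcohol (C14–OH); acetal, PMB ether and alkenes are inert to the hydride.

**Step 9**
Reactants: 17 (2E,6Z)-2-(2,2-diethoxyethyl)-6-{[(4-methoxybenzyl)oxy]methyl}deca-2,6,9-trien-1-ol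
Product: 18 tert-butyl{[(2E,6Z)-2-(2,2-diethoxyethyl)-6-{[(4-methoxybenzyl)oxy]methyl}deca-2,6,9-trien-1-yl]oxy}diphenylsilane
Conditions: TBDPSCl, imidazole, DMF, rt
Reagents that add atoms: tert-butyl(chloro)diphenylsilane, CC(C)(C)[Si](Cl)(c1ccccc1)c1ccccc1
Why: silylation of the primary allylic alcohol with a group that survives DDQ, Mitsunobu, metathesis, mild acid and the chromium step.

**Step 10**
Reactants: 18 tert-butyl{[(2E,6Z)-2-(2,2-diethoxyethyl)-6-{[(4-methoxybenzyl)oxy]methyl}deca-2,6,9-trien-1-yl]oxy}diphenylsilane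
Product: 19 (2Z)-2-[(3E)-4-{[(tert-butyldiphenylsilyl)oxy]methyl}-6,6-diethoxyhex-3-en-1-yl]hexa-2,5-dien-1-ol
Conditions: DDQ, CH2Cl2/pH 7 buffer, 0 °C
Reagents that add atoms: none
Why: oxidative PMB ether cleavage (benzylic hydride abstraction, then hydrolysis of the oxocarbenium ion); the silyl ether and acetal survive at neutral pH.

**Step 11**
Reactants: 19 (2Z)-2-[(3E)-4-{[(tert-butyldiphenylsilyl)oxy]methyl}-6,6-diethoxyhex-3-en-1-yl]hexa-2,5-dien-1-ol; 20 2-hydroxy-2-methylpropanoic acid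
Product: 21 (2Z)-2-[(3E)-4-{[(tert-butyldiphenylsilyl)oxy]methyl}-6,6-diethoxyhex-3-en-1-yl]hexa-2,5-dien-1-yl 2-hydroxy-2-methylpropanoate
Conditions: PPh3, DIAD, THF, 0 °C to rt
Reagents that add atoms: none
Why: Mitsunobu esterification; the carboxylate displaces the oxyphosphonium of the primary allylic alcohol by SN2, and the tertiary hydroxyl of the acid is neither acidic enough nor activated.

**Step 12**
Reactants: 21 (2Z)-2-[(3E)-4-{[(tert-butyldiphenylsilyl)oxy]methyl}-6,6-diethoxyhex-3-en-1-yl]hexa-2,5-dien-1-yl 2-hydroxy-2-methylpropanoate; 22 methyl 2-(bromomethyl)prop-2-enoate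
Product: 23 methyl (2Z,5Z,9E)-2-(bromomethyl)-10-{[(tert-butyldiphenylsilyl)oxy]methyl}-12,12-diethoxy-6-{[(2-hydroxy-2-methylpropanoyl)oxy]methyl}dodeca-2,5,9-trienoate
Conditions: second-generation Hoveyda–Grubbs catalyst (10 mol %), 1,4-benzoquinone (20 mol %), 22 (6 equiv), CH2Cl2, 40 °C
Reagents that add atoms: none
Why: olefin cross-metathesis of the only monosubstituted alkene with a 1,1-disubstituted acrylate, by analogy with methacrylate partners; the phosphine-free catalyst cannot be quaternised by the allylic bromide, the trisubstituted alkenes are spectators (ring closure onto them would need a trans-cycloheptene), and the geometry of the new alkene does not matter later.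

**Step 13**
Reactants: 23 methyl (2Z,5Z,9E)-2-(bromomethyl)-10-{[(tert-butyldiphenylsilyl)oxy]methyl}-12,12-diethoxy-6-{[(2-hydroxy-2-methylpropanoyl)oxy]methyl}dodeca-2,5,9-trienoate
Product: 24 methyl (2Z,5Z,9E)-2-(bromomethyl)-10-{[(tert-butyldiphenylsilyl)oxy]methyl}-6-{[(2-hydroxy-2-methylpropanoyl)oxy]methyl}-12-oxododeca-2,5,9-trienoate
Conditions: 10 % aq. oxalic acid on SiO2, CH2Cl2, rt
Reagents that add atoms: water, O
Why: mild acid hydrolysis of the acyclic diethyl acetal; silyl ether, esters and allylic bromide are untouched, and the β,γ-unsaturated aldehyde is filtered and used crude to avoid conjugation.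

**Step 14**
Reactants: 24 methyl (2Z,5Z,9E)-2-(bromomethyl)-10-{[(tert-butyldiphenylsilyl)oxy]methyl}-6-{[(2-hydroxy-2-methylpropanoyl)oxy]methyl}-12-oxododeca-2,5,9-trienoate
Product: 27 [(3aR,5Z,9E,11aS)-10-{[(tert-butyldiphenylsilyl)oxy]methyl}-3-methylidene-2-oxo-2,3,3a,4,7,8,11,11a-octahydrocyclodeca[b]furan-6-yl]methyl 2-hydroxy-2-methylpropanoate, via silyl ether 25 (not isolated), via hydroxy ester 26 (not isolated)
Conditions: CrCl2 (20 mol %), L* (22 mol %), i-Pr2NEt (40 mol %), Mn, Me3SiCl, THF, 24 added by syringe pump to 2 mM, rt; then aq. citric acid; PPTS (cat.), CH2Cl2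
Reagents that add atoms: none
Why: Proposed new method: divalent chromium (regenerated by Mn) turns the allylic bromide into an allyl complex of trivalent chromium bound to the chiral tridentate ligand; this equilibrating allyl species adds through C7 to the aldehyde in a chair six-membered transition state with both ring chains pseudo-equatorial, giving the anti adduct (7,8-trans) while the ligand selects the aldehyde face to set (7R,8S); Me3SiCl frees the catalyst, and the γ-hydroxy ester lactonises under acid; the closest known reactions are the intermolecular chromium-catalysed enantioselective 2-(alkoxycarbonyl)allylation–lactonisation of aldehydes with carbazole bis(oxazoline) ligands and the racemic Nozaki–Hiyama-type chromium macrocyclisations that give trans-fused germacranolides.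

**Step 15**
Reactants: 27 [(3aR,5Z,9E,11aS)-10-{[(tert-butyldiphenylsilyl)oxy]methyl}-3-methylidene-2-oxo-2,3,3a,4,7,8,11,11a-octahydrocyclodeca[b]furan-6-yl]methyl 2-hydroxy-2-methylpropanoate
Product: 28 [(3aR,5Z,9E,11aS)-10-(hydroxymethyl)-3-methylidene-2-oxo-2,3,3a,4,7,8,11,11a-octahydrocyclodeca[b]furan-6-yl]methyl 2-hydroxy-2-methylpropanoate
Conditions: HF·pyridine, pyridine, THF, 0 °C to rt
Reagents that add atoms: none
Why: fluoride cleavage of the silyl ether; the α-methylene lactone, allylic ester and both stereocentres are unaffected.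

**Compound list**
1 | 4-methoxybenzyl alcohol | COc1ccc(CO)cc1 | starting material
2 | 2,3-dibromoprop-1-ene | C=C(Br)CBr | starting material
3 | 1-{[(2-bromoprop-2-en-1-yl)oxy]methyl}-4-methoxybenzene | C=C(Br)COCc1ccc(OC)cc1 | intermediate
4 | N,N-dimethylformamide | CN(C)C=O | starting material
5 | {3-[(4-methoxybenzyl)oxy]prop-1-en-2-yl}lithium | [Li]C(=C)COCc1ccc(OC)cc1 | intermediate
6 | 2-{[(4-methoxybenzyl)oxy]methyl}prop-2-enal | C=C(C=O)COCc1ccc(OC)cc1 | intermediate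
7 | allylmagnesium bromide | C=CC[Mg]Br | starting material
8 | 2-{[(4-methoxybenzyl)oxy]methyl}hexa-1,5-dien-3-ol (racemic) | C=CCC(O)C(=C)COCc1ccc(OC)cc1 | intermediate
9 | triethyl orthoacetate | CC(OCC)(OCC)OCC | starting material
10 | 3-[(1-ethoxyethenyl)oxy]-2-{[(4-methoxybenzyl)oxy]methyl}hexa-1,5-diene (ketene acetal) | C=C(OCC)OC(CC=C)C(=C)COCc1ccc(OC)cc1 | intermediate
11 | ethyl (4Z)-4-{[(4-methoxybenzyl)oxy]methyl}octa-4,7-dienoate | CCOC(=O)CC/C(COCc1ccc(OC)cc1)=C/CC=C | intermediate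
12 | (4Z)-4-{[(4-methoxybenzyl)oxy]methyl}octa-4,7-dienal | O=CCC/C(COCc1ccc(OC)cc1)=C/CC=C | intermediate
13 | triethyl phosphonoacetate | CCOC(=O)CP(=O)(OCC)OCC | starting material
14 | 2-bromo-1,1-diethoxyethane | CCOC(CBr)OCC | starting material
15 | ethyl 2-(diethoxyphosphoryl)-4,4-diethoxybutanoate (racemic) | CCOC(=O)C(CC(OCC)OCC)P(=O)(OCC)OCC | intermediate
16 | ethyl (2E,6Z)-2-(2,2-diethoxyethyl)-6-{[(4-methoxybenzyl)oxy]methyl}deca-2,6,9-trienoate | CCOC(=O)/C(CC(OCC)OCC)=C/CC/C(COCc1ccc(OC)cc1)=C/CC=C | intermediate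
17 | (2E,6Z)-2-(2,2-diethoxyethyl)-6-{[(4-methoxybenzyl)oxy]methyl}deca-2,6,9-trien-1-ol | OC/C(CC(OCC)OCC)=C/CC/C(COCc1ccc(OC)cc1)=C/CC=C | intermediate
18 | tert-butyl{[(2E,6Z)-2-(2,2-diethoxyethyl)-6-{[(4-methoxybenzyl)oxy]methyl}deca-2,6,9-trien-1-yl]oxy}diphenylsilane | CC(C)(C)[Si](OC/C(CC(OCC)OCC)=C/CC/C(COCc1ccc(OC)cc1)=C/CC=C)(c1ccccc1)c1ccccc1 | intermediate
19 | (2Z)-2-[(3E)-4-{[(tert-butyldiphenylsilyl)oxy]methyl}-6,6-diethoxyhex-3-en-1-yl]hexa-2,5-dien-1-ol | CC(C)(C)[Si](OC/C(CC(OCC)OCC)=C/CC/C(CO)=C/CC=C)(c1ccccc1)c1ccccc1 | intermediate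
20 | 2-hydroxy-2-methylpropanoic acid | CC(C)(O)C(=O)O | starting material
21 | (2Z)-2-[(3E)-4-{[(tert-butyldiphenylsilyl)oxy]methyl}-6,6-diethoxyhex-3-en-1-yl]hexa-2,5-dien-1-yl 2-hydroxy-2-methylpropanoate | CC(C)(C)[Si](OC/C(CC(OCC)OCC)=C/CC/C(COC(=O)C(C)(C)O)=C/CC=C)(c1ccccc1)c1ccccc1 | intermediate
22 | methyl 2-(bromomethyl)prop-2-enoate | C=C(CBr)C(=O)OC | starting material
23 | methyl (2Z,5Z,9E)-2-(bromomethyl)-10-{[(tert-butyldiphenylsilyl)oxy]methyl}-12,12-diethoxy-6-{[(2-hydroxy-2-methylpropanoyl)oxy]methyl}dodeca-2,5,9-trienoate | CC(C)(C)[Si](OC/C(CC(OCC)OCC)=C/CC/C(COC(=O)C(C)(C)O)=C/C/C=C(\CBr)C(=O)OC)(c1ccccc1)c1ccccc1 | intermediate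
24 | methyl (2Z,5Z,9E)-2-(bromomethyl)-10-{[(tert-butyldiphenylsilyl)oxy]methyl}-6-{[(2-hydroxy-2-methylpropanoyl)oxy]methyl}-12-oxododeca-2,5,9-trienoate | CC(C)(C)[Si](OC/C(CC=O)=C/CC/C(COC(=O)C(C)(C)O)=C/C/C=C(\CBr)C(=O)OC)(c1ccccc1)c1ccccc1 | intermediate
25 | methyl 2-[(1R,2S,4E,8Z)-4-{[(tert-butyldiphenylsilyl)oxy]methyl}-8-{[(2-hydroxy-2-methylpropanoyl)oxy]methyl}-2-[(trimethylsilyl)oxy]cyclodeca-4,8-dien-1-yl]prop-2-enoate | C=C(C(=O)OC)[C@H]1C/C=C(COC(=O)C(C)(C)O)/CC/C=C(CO[Si](c2ccccc2)(c2ccccc2)C(C)(C)C)\C[C@@H]1O[Si](C)(C)C | intermediate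
26 | methyl 2-[(1R,2S,4E,8Z)-4-{[(tert-butyldiphenylsilyl)oxy]methyl}-2-hydroxy-8-{[(2-hydroxy-2-methylpropanoyl)oxy]methyl}cyclodeca-4,8-dien-1-yl]prop-2-enoate | C=C(C(=O)OC)[C@H]1C/C=C(COC(=O)C(C)(C)O)/CC/C=C(CO[Si](c2ccccc2)(c2ccccc2)C(C)(C)C)\C[C@@H]1O | intermediate
27 | [(3aR,5Z,9E,11aS)-10-{[(tert-butyldiphenylsilyl)oxy]methyl}-3-methylidene-2-oxo-2,3,3a,4,7,8,11,11a-octahydrocyclodeca[b]furan-6-yl]methyl 2-hydroxy-2-methylpropanoate | C=C1C(=O)O[C@H]2C/C(CO[Si](c3ccccc3)(c3ccccc3)C(C)(C)C)=C\CC/C(COC(=O)C(C)(C)O)=C/C[C@H]12 | intermediate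
28 | [(3aR,5Z,9E,11aS)-10-(hydroxymethyl)-3-methylidene-2-oxo-2,3,3a,4,7,8,11,11a-octahydrocyclodeca[b]furan-6-yl]methyl 2-hydroxy-2-methylpropanoate | C=C1C(=O)O[C@H]2C/C(CO)=C\CC/C(COC(=O)C(C)(C)O)=C/C[C@H]12 | target

**Step count and risks**
Total steps: 15. Longest linear sequence: 14 (steps 1 to 5, then 7 to 15; step 6 is a one-step side branch).

The three steps most likely to fail:

Step 14 (the new asymmetric ring closure; both the enantio- and the anti-selectivity are unproven in a macrocyclisation). Fallback: give up catalyst control and resolve. It sets out from 24: ring closure with excess CrCl2 in THF without ligand at 2 mM, then PPTS, gives the racemic trans-lactone, a 1:1 mixture of 27 and its (3aS,11aR) enantiomer F1. Preparative chromatography on a chiral stationary phase removes the enantiomer F1, and the route is rejoined at 27.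

Step 12 (cross-metathesis with a hindered, electrophilic bromo-acrylate). Fallback: make the same bromide by carbonyl chemistry at C7, which needs an oxygen on C7 from the start. It sets out from vinyllithium 5: addition to 3-[(tert-butyldimethylsilyl)oxy]propanal gives the racemic silyloxy allylic alcohol F2. MeC(OEt)3/EtCO2H at 140 °C (through the silyloxy ketene acetal F3) gives the silyloxy heptenoate F4, and i-Bu2AlH at −78 °C gives the silyloxy heptenal F5. The sodium salt of 15 gives the silyloxy nonadienoate F6, i-Bu2AlH gives the silyloxy nonadienol F7, and TBDPSCl gives the bis-silyl ether F8. DDQ gives the C15 alcohol F9, and PPh3/DIAD with 20 gives the bis-silyl hydroxyisobutyrate F10. PPTS in EtOH removes only the primary tert-butyldimethylsilyl group to give the C7 alcohol F11, and Dess–Martin periodinane gives the C7 aldehyde F12. The vinylalane F13 (from methyl propiolate, i-Bu2AlH and N-methylmorpholine N-oxide) adds to F12 to give the Baylis–Hillman-type alcohol F14. N-Bromosuccinimide/Me2S converts this with allylic transposition into 23, where the route is rejoined.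

Step 6 (SN2 on a β,β-dialkoxy bromide is slow and elimination competes). Fallback: bring in the acetal carbon as an alkene. It sets out from 13: NaH and allyl bromide give the allylated phosphonate ethyl 2-(diethoxyphosphoryl)pent-4-enoate F15. Ozone, then Me2S, gives the aldehyde ethyl 2-(diethoxyphosphoryl)-4-oxobutanoate F16. EtOH, PPTS and molecular sieves acetalise it to 15, where the route is rejoined.

**Further compounds**
F1 | step 14 | [(3aS,5Z,9E,11aR)-10-{[(tert-butyldiphenylsilyl)oxy]methyl}-3-methylidene-2-oxo-2,3,3a,4,7,8,11,11a-octahydrocyclodeca[b]furan-6-yl]methyl 2-hydroxy-2-methylpropanoate (enantiomer of 27) | C=C1C(=O)O[C@@H]2C/C(CO[Si](c3ccccc3)(c3ccccc3)C(C)(C)C)=C\CC/C(COC(=O)C(C)(C)O)=C/C[C@@H]12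
F2 | step 12 | 5-[(tert-butyldimethylsilyl)oxy]-2-{[(4-methoxybenzyl)oxy]methyl}pent-1-en-3-ol (racemic) | C=C(COCc1ccc(OC)cc1)C(O)CCO[Si](C)(C)C(C)(C)C
F3 | step 12 | tert-butyl({3-[(1-ethoxyethenyl)oxy]-4-{[(4-methoxybenzyl)oxy]methyl}pent-4-en-1-yl}oxy)dimethylsilane | C=C(OCC)OC(CCO[Si](C)(C)C(C)(C)C)C(=C)COCc1ccc(OC)cc1
F4 | step 12 | ethyl (4Z)-7-[(tert-butyldimethylsilyl)oxy]-4-{[(4-methoxybenzyl)oxy]methyl}hept-4-enoate | CCOC(=O)CC/C(COCc1ccc(OC)cc1)=C/CCO[Si](C)(C)C(C)(C)C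
F5 | step 12 | (4Z)-7-[(tert-butyldimethylsilyl)oxy]-4-{[(4-methoxybenzyl)oxy]methyl}hept-4-enal | O=CCC/C(COCc1ccc(OC)cc1)=C/CCO[Si](C)(C)C(C)(C)C
F6 | step 12 | ethyl (2E,6Z)-9-[(tert-butyldimethylsilyl)oxy]-2-(2,2-diethoxyethyl)-6-{[(4-methoxybenzyl)oxy]methyl}nona-2,6-dienoate | CCOC(=O)/C(CC(OCC)OCC)=C/CC/C(COCc1ccc(OC)cc1)=C/CCO[Si](C)(C)C(C)(C)C
F7 | step 12 | (2E,6Z)-9-[(tert-butyldimethylsilyl)oxy]-2-(2,2-diethoxyethyl)-6-{[(4-methoxybenzyl)oxy]methyl}nona-2,6-dien-1-ol | OC/C(CC(OCC)OCC)=C/CC/C(COCc1ccc(OC)cc1)=C/CCO[Si](C)(C)C(C)(C)C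
F8 | step 12 | (2E,6Z)-9-[(tert-butyldimethylsilyl)oxy]-1-[(tert-butyldiphenylsilyl)oxy]-2-(2,2-diethoxyethyl)-6-{[(4-methoxybenzyl)oxy]methyl}nona-2,6-diene | CC(C)(C)[Si](OC/C(CC(OCC)OCC)=C/CC/C(COCc1ccc(OC)cc1)=C/CCO[Si](C)(C)C(C)(C)C)(c1ccccc1)c1ccccc1
F9 | step 12 | (2Z)-5-[(tert-butyldimethylsilyl)oxy]-2-[(3E)-4-{[(tert-butyldiphenylsilyl)oxy]methyl}-6,6-diethoxyhex-3-en-1-yl]pent-2-en-1-ol | CC(C)(C)[Si](OC/C(CC(OCC)OCC)=C/CC/C(CO)=C/CCO[Si](C)(C)C(C)(C)C)(c1ccccc1)c1ccccc1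
F10 | step 12 | (2Z)-5-[(tert-butyldimethylsilyl)oxy]-2-[(3E)-4-{[(tert-butyldiphenylsilyl)oxy]methyl}-6,6-diethoxyhex-3-en-1-yl]pent-2-en-1-yl 2-hydroxy-2-methylpropanoate | CC(C)(C)[Si](OC/C(CC(OCC)OCC)=C/CC/C(COC(=O)C(C)(C)O)=C/CCO[Si](C)(C)C(C)(C)C)(c1ccccc1)c1ccccc1
F11 | step 12 | (2Z)-2-[(3E)-4-{[(tert-butyldiphenylsilyl)oxy]methyl}-6,6-diethoxyhex-3-en-1-yl]-5-hydroxypent-2-en-1-yl 2-hydroxy-2-methylpropanoate | CC(C)(C)[Si](OC/C(CC(OCC)OCC)=C/CC/C(COC(=O)C(C)(C)O)=C/CCO)(c1ccccc1)c1ccccc1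
F12 | step 12 | (2Z)-2-[(3E)-4-{[(tert-butyldiphenylsilyl)oxy]methyl}-6,6-diethoxyhex-3-en-1-yl]-5-oxopent-2-en-1-yl 2-hydroxy-2-methylpropanoate | CC(C)(C)[Si](OC/C(CC(OCC)OCC)=C/CC/C(COC(=O)C(C)(C)O)=C/CC=O)(c1ccccc1)c1ccccc1
F13 | step 12 | methyl 2-[bis(2-methylpropyl)alumanyl]prop-2-enoate | C=C([Al](CC(C)C)CC(C)C)C(=O)OC
F14 | step 12 | methyl (5Z,9E)-10-{[(tert-butyldiphenylsilyl)oxy]methyl}-12,12-diethoxy-3-hydroxy-6-{[(2-hydroxy-2-methylpropanoyl)oxy]methyl}-2-methylidenedodeca-5,9-dienoate (racemic at C3) | CC(C)(C)[Si](OC/C(CC(OCC)OCC)=C/CC/C(COC(=O)C(C)(C)O)=C/CC(O)C(=C)C(=O)OC)(c1ccccc1)c1ccccc1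
F15 | step 6 | ethyl 2-(diethoxyphosphoryl)pent-4-enoate (racemic) | CCOC(=O)C(CC=C)P(=O)(OCC)OCC
F16 | step 6 | ethyl 2-(diethoxyphosphoryl)-4-oxobutanoate (racemic) | CCOC(=O)C(CC=O)P(=O)(OCC)OCC
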